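Cuts: once the phenol protecting groups are set aside, the aryl–CHO and aryl–C(O)iPr bonds are cut first, then the aryl–C7′ bond, and finally C1–C7′, C2–C3 and C4–O together (eudesmane numbering, C7′ = benzylic carbon).
Enabling feature: in ring A (C1–C2–C3–C4–C5–C10) the only functionalised carbons, C1 (CH bearing C7′) and C4 (C(OH)CH3), stand 1,4 to each other across the C5–C10 fusion bond. Opening C2–C3 therefore leaves the 1,5-diene C2=C1–C10–C5–C4=C3, and ring B with C5, C7, C10, Me-10 and the C7 isopropenyl group is then (−)-β-elemene.
Forward: ring B is purchased and ring A closes in step 1 together with the C4–O and C1–C7′ bonds. C7′ is then converted to an organozinc and joined to iodinated tris-MOM phloroglucinol, and the arene receives the isobutyryl and formyl carbons by two directed lithiations.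
Stereochemistry: C5, C7 and C10 are those of β-elemene. C1 and C4 arise in step 1 from anti addition across both alkenes in a chair, and once C7′ is reduced (step 2) none of the five centres can epimerise.

Key step: step 1

Remark: α and β refer to the usual eudesmane drawing (trans-decalin, Me-10 β, H-5 α, 7β-isopropenyl). Commercial (−)-β-elemene is taken to be the (1S,2S,4R) enantiomer, whose three centres map unchanged onto C10, C5 and C7 of the target.

Step 1
Reactants: 1 (−)-β-elemene
Product: 3 4α-hydroxyeudesm-11-ene-1β-carboxylic acid, via σ-alkylpalladium chloride 2 (not isolated)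
Conditions: PdCl2(MeCN)2 (10 mol %), p-benzoquinone (2 equiv), CO (3 bar), THF–H2O 4:1, 23 °C
Reagents that add atoms: water, O; carbon monoxide, [C-]#[O+]
Why: Proposed new method: Pd(II) should bind the monosubstituted C1=C2 vinyl group in preference to either 1,1-disubstituted alkene, after which the CH2 terminus (C3) of the neighbouring equatorial isopropenyl group attacks C2 anti to the metal through a chair, closing ring A in a mode that is 6-endo-trig at both alkenes and leaving an equatorial (β) C1–Pd σ-bond and cationic character at tertiary C4. Water should add to C4 anti to the newly formed C2–C3 bond, i.e. along the equatorial α trajectory (the β side also carries axial Me-10), which sets 4α-OH/4β-Me and gives 2, while the trans ring fusion follows from the diequatorial diene arms held by C5 and C10. Migratory insertion of CO proceeds with retention at C1, attack of water on the acyl–Pd bond releases the equatorial 1β-acid, and benzoquinone together with the two liberated protons returns Pd(0) to Pd(II), an oxidant being indispensable for turnover. The closest known reaction types are the Pd(II)-catalysed Cope rearrangement of 2-alkyl-1,5-dienes, which passes through the same palladated cyclohexyl cation, Pd(II)/Pt(II)-initiated cation–olefin cyclisations of 1,5-dienes ended by tethered O-nucleophiles, and hydroxy- or alkoxypalladation–carbonylation of alkenes, but their merger with an external water trap has not been shown. The step needs vinyl-over-isopropenyl binding (degree of alkene substitution), C3–C2 rather than C4–C2 bonding (tertiary against primary cation), hydration faster than C5–C10 fragmentation or proton loss (fragmentation leads uphill to the strained ten-membered diene, and water is in large excess under base-free conditions), and CO insertion faster than β-hydride elimination (CO pressure, with β-hydrogens only on C2 because C10 is quaternary). The remote isopropenyl group on C7 lies too far from any other alkene to cyclise and, being 1,1-disubstituted, is a poor ligand for Pd(II), so it should survive.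

Step 2
Reactants: 3 4α-hydroxyeudesm-11-ene-1β-carboxylic acid
Product: 4 (4α-hydroxyeudesm-11-en-1β-yl)methanol
Conditions: LiAlH4 (3 equiv), THF, 0 °C to reflux; then H2O
Reagents that add atoms: none
Why: Hydride reduction of a carboxylic acid: LiAlH4 first forms the carboxylate and the C4 alkoxide, which rules out enolisation at C1, and it does not touch the isolated alkene, so the 1β configuration should pass unchanged into the primary alcohol.

Step 3
Reactants: 4 (4α-hydroxyeudesm-11-en-1β-yl)methanol
Product: 5 1β-(iodomethyl)eudesm-11-en-4α-ol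
Conditions: I2, PPh3, imidazole, CH2Cl2, 0 to 23 °C
Reagents that add atoms: iodine, II
Why: Appel-type iodination (Garegg–Samuelsson conditions): only the primary oxyphosphonium salt can be displaced by iodide in an SN2 sense, the imidazole buffer should keep the tertiary C4 alcohol from ionising, and no stereocentre takes part.

Step 4
Reactants: 6 phloroglucinol
Product: 7 1,3,5-tris(methoxymethoxy)benzene
Conditions: MOMCl (4 equiv), iPr2NEt (5 equiv), DMF, 0 to 23 °C
Reagents that add atoms: chloromethyl methyl ether, COCCl
Why: O-Alkylation of the phenols with an α-chloro ether (MOM acetal formation) is routine for phloroglucinol under amine base, and OMOM groups are chosen because they direct the later lithiations and leave under mild aqueous acid.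

Step 5
Reactants: 7 1,3,5-tris(methoxymethoxy)benzene
Product: 8 2-iodo-1,3,5-tris(methoxymethoxy)benzene
Conditions: NIS (1.0 equiv), MeCN, 0 °C, dark
Reagents that add atoms: N-iodosuccinimide, O=C1CCC(=O)N1I
Why: Electrophilic aromatic iodination (SEAr) of a trialkoxybenzene needs no acid activator, and with one equivalent of NIS the three equivalent ring positions should be iodinated only once because the first iodine hinders and deactivates the ring.

Step 6
Reactants: 5 1β-(iodomethyl)eudesm-11-en-4α-ol; 8 2-iodo-1,3,5-tris(methoxymethoxy)benzene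
Product: 10 1β-[2,4,6-tris(methoxymethoxy)benzyl]eudesm-11-en-4α-ol, via alkylzinc iodide 9 (not isolated)
Conditions: 5, Zn dust (activated), LiCl, THF, 40 °C; then 8, Pd(OAc)2 (4 mol %), SPhos (8 mol %), THF, 23 to 50 °C
Reagents that add atoms: none
Why: Negishi sp3–sp2 cross-coupling: zinc enters the C–I bond by electron transfer and is therefore indifferent to the β-branching that would slow an SN2 route, alkylzinc halides tolerate a hindered free alcohol, a bulky electron-rich biarylphosphine is the established answer to di-ortho-substituted aryl halides and to β-hydride elimination from primary alkyl–Pd species, and C1 is not touched.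

Step 7
Reactants: 10 1β-[2,4,6-tris(methoxymethoxy)benzyl]eudesm-11-en-4α-ol; 11 isobutyraldehyde
Product: 13 1β-[3-(1-hydroxy-2-methylpropyl)-2,4,6-tris(methoxymethoxy)benzyl]eudesm-11-en-4α-ol (carbinol epimers), via aryllithium alkoxide 12 (not isolated)
Conditions: n-BuLi (2.2 equiv), THF, 0 °C; 11, −78 to 0 °C; then H2O
Reagents that add atoms: none
Why: Directed ortho-metalation followed by 1,2-addition to an aldehyde: the first equivalent of base is spent on the C4 hydroxyl, the second removes one of the two equivalent ring hydrogens flanked by two OMOM groups, and the new carbinol centre forms without control, which is harmless because step 9 erases it.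

Step 8
Reactants: 13 1β-[3-(1-hydroxy-2-methylpropyl)-2,4,6-tris(methoxymethoxy)benzyl]eudesm-11-en-4α-ol
Product: 15 3-[(4α-hydroxyeudesm-11-en-1β-yl)methyl]-5-(1-hydroxy-2-methylpropyl)-2,4,6-tris(methoxymethoxy)benzaldehyde, via trilithiated intermediate 14 (not isolated)
Conditions: n-BuLi (3.5 equiv), THF, 0 °C; DMF, −78 to 23 °C; then H2O
Reagents that add atoms: N,N-dimethylformamide, CN(C)C=O
Why: A second directed ortho-metalation with DMF formylation: both hydroxyls are masked in situ as lithium alkoxides, the last ring hydrogen again lies between two OMOM groups, and the hemiaminal alkoxide formed with DMF collapses to the aldehyde only on quenching.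

Step 9
Reactants: 15 3-[(4α-hydroxyeudesm-11-en-1β-yl)methyl]-5-(1-hydroxy-2-methylpropyl)-2,4,6-tris(methoxymethoxy)benzaldehyde
Product: 16 3-[(4α-hydroxyeudesm-11-en-1β-yl)methyl]-5-isobutyryl-2,4,6-tris(methoxymethoxy)benzaldehyde
Conditions: Dess–Martin periodinane, CH2Cl2, 0 to 23 °C
Reagents that add atoms: none
Why: Dess–Martin oxidation converts the secondary benzylic alcohol into the aryl ketone under near-neutral conditions that leave the aldehyde, the tertiary C4 alcohol (no carbinol hydrogen), the MOM acetals and the alkene alone, and it removes the stereorandom carbinol centre.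

Step 10
Reactants: 16 3-[(4α-hydroxyeudesm-11-en-1β-yl)methyl]-5-isobutyryl-2,4,6-tris(methoxymethoxy)benzaldehyde
Product: 17 3-[(4α-hydroxyeudesm-11-en-1β-yl)methyl]-2,4,6-trihydroxy-5-isobutyrylbenzaldehyde (CNP0498016.1)
Conditions: 2 M aq HCl–THF 1:2, 40 °C
Reagents that add atoms: none
Why: Acid-catalysed acetal hydrolysis: each aryl MOM ether lies ortho to a carbonyl group whose hydrogen bond to the emerging phenol eases cleavage, so dilute aqueous acid should suffice and stay below what is needed to ionise the equatorial tertiary C4 alcohol or protonate the isopropenyl group.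

Compound list
1 | (−)-β-elemene, (1S,2S,4R)-1-ethenyl-1-methyl-2,4-di(prop-1-en-2-yl)cyclohexane | C=C(C)[C@@H]1CC[C@@](C)(C=C)[C@H](C(C)=C)C1 | starting material
2 | chloro(4α-hydroxyeudesm-11-en-1β-yl)palladium(II), further ligands (CO, solvent) omitted | C=C(C)[C@@H]1CC[C@@]2(C)[C@H]([Pd]Cl)CC[C@@](C)(O)[C@@H]2C1 | intermediate
3 | 4α-hydroxyeudesm-11-ene-1β-carboxylic acid | C=C(C)[C@@H]1CC[C@@]2(C)[C@H](C(=O)O)CC[C@@](C)(O)[C@@H]2C1 | intermediate
4 | (4α-hydroxyeudesm-11-en-1β-yl)methanol | C=C(C)[C@@H]1CC[C@@]2(C)[C@H](CO)CC[C@@](C)(O)[C@@H]2C1 | intermediate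
5 | 1β-(iodomethyl)eudesm-11-en-4α-ol | C=C(C)[C@@H]1CC[C@@]2(C)[C@H](CI)CC[C@@](C)(O)[C@@H]2C1 | intermediate
6 | phloroglucinol | Oc1cc(O)cc(O)c1 | starting material
7 | 1,3,5-tris(methoxymethoxy)benzene | COCOc1cc(OCOC)cc(OCOC)c1 | intermediate
8 | 2-iodo-1,3,5-tris(methoxymethoxy)benzene | COCOc1cc(OCOC)c(I)c(OCOC)c1 | intermediate
9 | [(4α-hydroxyeudesm-11-en-1β-yl)methyl]zinc iodide | C=C(C)[C@@H]1CC[C@@]2(C)[C@H](C[Zn]I)CC[C@@](C)(O)[C@@H]2C1 | intermediate
10 | 1β-[2,4,6-tris(methoxymethoxy)benzyl]eudesm-11-en-4α-ol | C=C(C)[C@@H]1CC[C@@]2(C)[C@H](Cc3c(OCOC)cc(OCOC)cc3OCOC)CC[C@@](C)(O)[C@@H]2C1 | intermediate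
11 | isobutyraldehyde | CC(C)C=O | starting material
12 | 3′-lithio derivative of 10 as its C4 lithium alkoxide | C=C(C)[C@@H]1CC[C@@]2(C)[C@H](Cc3c(OCOC)cc(OCOC)c([Li])c3OCOC)CC[C@@](C)(O[Li])[C@@H]2C1 | intermediate
13 | 1β-[3-(1-hydroxy-2-methylpropyl)-2,4,6-tris(methoxymethoxy)benzyl]eudesm-11-en-4α-ol, carbinol epimers | C=C(C)[C@@H]1CC[C@@]2(C)[C@H](Cc3c(OCOC)cc(OCOC)c(C(O)C(C)C)c3OCOC)CC[C@@](C)(O)[C@@H]2C1 | intermediate
14 | ring-lithiated 13 as its bis(lithium alkoxide) | C=C(C)[C@@H]1CC[C@@]2(C)[C@H](Cc3c(OCOC)c([Li])c(OCOC)c(C(O[Li])C(C)C)c3OCOC)CC[C@@](C)(O[Li])[C@@H]2C1 | intermediate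
15 | 3-[(4α-hydroxyeudesm-11-en-1β-yl)methyl]-5-(1-hydroxy-2-methylpropyl)-2,4,6-tris(methoxymethoxy)benzaldehyde, carbinol epimers | C=C(C)[C@@H]1CC[C@@]2(C)[C@H](Cc3c(OCOC)c(C=O)c(OCOC)c(C(O)C(C)C)c3OCOC)CC[C@@](C)(O)[C@@H]2C1 | intermediate
16 | 3-[(4α-hydroxyeudesm-11-en-1β-yl)methyl]-5-isobutyryl-2,4,6-tris(methoxymethoxy)benzaldehyde | C=C(C)[C@@H]1CC[C@@]2(C)[C@H](Cc3c(OCOC)c(C=O)c(OCOC)c(C(=O)C(C)C)c3OCOC)CC[C@@](C)(O)[C@@H]2C1 | intermediate
17 | 3-[(4α-hydroxyeudesm-11-en-1β-yl)methyl]-2,4,6-trihydroxy-5-isobutyrylbenzaldehyde (CNP0498016.1) | C=C(C)[C@@H]1CC[C@@]2(C)[C@H](Cc3c(O)c(C=O)c(O)c(C(=O)C(C)C)c3O)CC[C@@](C)(O)[C@@H]2C1 | target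

Total step count: 10.
Longest linear sequence: 8 steps from 1 (steps 1, 2, 3, 6, 7, 8, 9, 10). Steps 4 and 5 form the two-step arene branch.

Steps most likely to fail

1. Step 1 (the step carrying the new-method label).
- **What may go wrong:** The C4 cation may lose a proton instead of being hydrated. β-Hydride elimination towards C2 may occur before CO inserts. Wacker-type hydroxypalladation or hydroxycarbonylation of the vinyl group may compete with carbocyclisation. Pd(II) and oxidant may also be consumed unproductively by CO and water.
- **Fallback:** It uses known reaction types only, sets out from 1 and returns at 4. In this detour the terminal vinyl carbon ends up as C7′, and C2 and C3 come from allyl bromide.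
 - Rh(I)-catalysed hydroboration with catecholborane (RhCl(PPh3)3, THF) distinguishes mono- from 1,1-disubstituted alkenes and should give the catechol boronate F1.
 - F1 is oxidised (NaOH, H2O2) to the primary alcohol F2.
 - TEMPO/PhI(OAc)2 in aqueous MeCN leads to the acetic acid F3, and MeI/K2CO3 to the methyl ester F4.
 - Enolate allylation (LDA, allyl bromide) gives the α-allyl ester F5 as C1 epimers.
 - Ring-closing metathesis (second-generation Grubbs catalyst, dilute CH2Cl2) can engage only the adjacent isopropenyl group.
 - After equilibration with NaOMe/MeOH to the equatorial ester, this should give methyl eudesma-3,11-diene-1β-carboxylate F6.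
 - mCPBA (1 equiv, low temperature) should epoxidise the trisubstituted C3=C4 alkene in preference to the isopropenyl group, from the α face away from Me-10, giving the 3α,4α-epoxide F7.
 - LiAlH4 in refluxing THF then delivers hydride to the less substituted C3 and reduces the ester, giving 4.

2. Step 6.
- **What may go wrong:** Oxidative addition and transmetalation may be sluggish at the crowded, electron-rich aryl iodide. That would leave time for protonolysis of the C–Zn bond by the free hydroxyl or for β-hydride elimination at palladium.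
- **Fallback:** It sets out from 4, with 7 as the arene source, and returns at 10.
 - Dess–Martin oxidation of the primary alcohol should give the 1β-carbaldehyde F8.
 - 7 is deprotonated with n-BuLi (THF, 0 °C) to the aryllithium F9.
 - An excess of F9 adds to F8 to give the benzylic alcohol F10 as carbinol epimers.
 - Ionic hydrogenation (Et3SiH, TFA, CH2Cl2, −78 °C) removes the benzylic oxygen through the highly stabilised trialkoxybenzyl cation, which should ionise well before the C4 alcohol, and gives 10.

3. Step 8.
- **What may go wrong:** Ring deprotonation of the aggregated dialkoxide may be incomplete or slow. Forcing it could bring competing metalation at the allylic or benzylic positions.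
- **Fallback:** It sets out from 13 and returns at 14.
 - The remaining ring position is the most nucleophilic site of the molecule and should be iodinated by NIS (MeCN, 0 °C) to the aryl iodide F11.
 - n-BuLi (3.3 equiv, THF, −78 °C) then deprotonates both hydroxyls and effects fast iodine–lithium exchange, so that 14 is reached by halogen–metal exchange instead of C–H deprotonation and is quenched with DMF as in step 8.

Further compounds
F1 | step 1 | catechol boronate of β-elemene (vinyl group converted to CH2CH2–B(catecholate)) | C=C(C)[C@@H]1CC[C@@](C)(CCB2Oc3ccccc3O2)[C@H](C(C)=C)C1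
F2 | step 1 | primary alcohol (vinyl group of β-elemene converted to CH2CH2OH) | C=C(C)[C@@H]1CC[C@@](C)(CCO)[C@H](C(C)=C)C1
F3 | step 1 | acetic acid (vinyl group of β-elemene converted to CH2CO2H) | C=C(C)[C@@H]1CC[C@@](C)(CC(=O)O)[C@H](C(C)=C)C1
F4 | step 1 | methyl ester of F3 | C=C(C)[C@@H]1CC[C@@](C)(CC(=O)OC)[C@H](C(C)=C)C1
F5 | step 1 | α-allyl ester (C1 epimers) | C=C(C)[C@@H]1CC[C@@](C)(C(CC=C)C(=O)OC)[C@H](C(C)=C)C1
F6 | step 1 | methyl eudesma-3,11-diene-1β-carboxylate | C=C(C)[C@@H]1CC[C@@]2(C)[C@H](C(=O)OC)CC=C(C)[C@@H]2C1
F7 | step 1 | methyl 3α,4α-epoxyeudesm-11-ene-1β-carboxylate | C=C(C)[C@@H]1CC[C@@]2(C)[C@H](C(=O)OC)C[C@H]3O[C@@]3(C)[C@@H]2C1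
F8 | step 6 | 4α-hydroxyeudesm-11-ene-1β-carbaldehyde | C=C(C)[C@@H]1CC[C@@]2(C)[C@H](C=O)CC[C@@](C)(O)[C@@H]2C1
F9 | step 6 | 2-lithio-1,3,5-tris(methoxymethoxy)benzene | [Li]c1c(OCOC)cc(OCOC)cc1OCOC
F10 | step 6 | 1β-{hydroxy[2,4,6-tris(methoxymethoxy)phenyl]methyl}eudesm-11-en-4α-ol (carbinol epimers) | C=C(C)[C@@H]1CC[C@@]2(C)[C@H](C(O)c3c(OCOC)cc(OCOC)cc3OCOC)CC[C@@](C)(O)[C@@H]2C1
F11 | step 8 | 1β-[3-(1-hydroxy-2-methylpropyl)-5-iodo-2,4,6-tris(methoxymethoxy)benzyl]eudesm-11-en-4α-ol (carbinol epimers) | C=C(C)[C@@H]1CC[C@@]2(C)[C@H](Cc3c(OCOC)c(I)c(OCOC)c(C(O)C(C)C)c3OCOC)CC[C@@](C)(O)[C@@H]2C1
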